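(The readings were generated by integration from invented constants; noise was put on by code.)

Read the earlier runs for a single quantity.

| setting | north-east | east | south-east | flask |
|---|---|---|---|---|
| solid electrophile | 1 M | 1 M | 1 M | 1.0 M |
| nucleophile | 0.90 M | 0.90 M | 0.45 M | 0.900 M |
| protic impurity | 0.20 M | 0.20 M | 0.20 M | 0.200 M |
| scavenger | 0.34 M | 0.75 M | 0.50 M | 0.500 M |
| remark | run made earlier | run made earlier | run made earlier |  |
| time |  |  |  | 5.0 min |

- north-east (time / min: solid electrophile / %, target / %): 0.200: 99.8, 0.2; 0.667: 99.3, 0.2; 1.00: 98.7, 0.9; 1.50: 97.9, 2.0; 2.50: 97.1, 2.4; 3.00: 96.6, 2.8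
- east (time / min: solid electrophile / %, target / %): 0.500: 99.6, 0.5; 1.00: 98.9, 1.2; 1.50: 98.2, 1.2; 2.00: 98.1, 2.0; 2.50: 97.1, 2.3; 3.00: 96.8, 3.1
- south-east (time / min: solid electrophile / %, target / %): 0.250: 99.7, 0.3; 0.417: 99.3, 0.3; 0.833: 99.9, 0.1; 1.50: 98.4, 1.3; 3.00: 96.3, 2.6

(scatter of a reading: 0.3 percentage points)

- at the start none of the solid electrophile is in solution
- what has only dissolved of solid electrophile counts as not reacted
- the earlier runs do not show how much of nucleophile is bound; that part of a forecast is a guess

- part of the solid electrophile that has reacted (what has only dissolved counts as not reacted) at 5.0 min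
- share of free nucleophile in free nucleophile and protonated nucleophile together, at 5.0 min

At 3.00 min the south-east run, with 0.45 M of nucleophile and 0.50 M of scavenger, reads 2.6% of target; the north-east run, with 0.90 M and 0.34 M, reads 2.8%; the east run, with 0.90 M and 0.75 M, reads 3.1%, against a scatter of 0.3 percentage points. That pattern reads as dissolution of the solid being the rate-limiting step, so a straight line in time is the thing to bracket. From above, solid lost, averaged over the last readings, gives 0.0114 M/min, which also counts what has only dissolved, so at 5.0 min the bound is 5.72%. From below, target gives 0.00944 M/min, which misses whatever reacted to something else, so the bound is 4.72%.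

This reckoning takes the middle: the feed rate, the molarity of electrophile reacted per minute, 0.0104 M/min, which gives 5.22%. Put back in, that answer spends 0.0520 M of the solid. Even with twice that amount of nucleophile gone, 0.796 M stands, more than the 0.45 M charged in the south-east run, so this reckoning keeps its straight line and a second round returns 5.22%.

The forecast gives 5.7%, level with the upper bound, and says that the rate “suggests dissolution of the solid limits it”. For the share of free nucleophile, which no reading shows, it guesses 90%.

The flask gives 5.16%, less than the upper bound and more than the lower, with 94.4% of the nucleophile pair free.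

    nucleophile + acid set free ⇌ protonated nucleophile, settled at all times (K = 4100 /M)
    acid set free + scavenger → scavenged by-product (k = 0.250 /M/s)
    electrophile + nucleophile → acid set free + target (k = 0.140 /M/s)
    electrophile + protic impurity → quenched substrate (k = 0.0470 /M/s)
    solid electrophile ⇌ electrophile, rate k5*(cs5 - [electrophile]) while solid is left; crystals form when [electrophile] > cs5 (solubility = 0.0720 M, k = 0.00250 /s)
    nucleophile + acid set free ⇌ idle adduct, settled at all times (K = 0.780 /M)

At 5.00 min the flask still holds 94.7% as solid electrophile and 89% of its nucleophile unbound, with electrophile at 0.144%, made 1.00 times as fast as it is used up. The neighbour flask charged with 0.40 M of solid electrophile takes the same reckoning: the feed rate 0.0104 M/min over 5.0 min, set on that smaller charge, gives 13.0%. That neighbour flask gives 12.9%, with 89% of its nucleophile left and target at 12.0%.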